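## Retrosynthetic overview
1. The exocyclic (E)-C=C comes from an aldol/mesylation/E1cB union of (S)-5-(2-methylprop-1-enyl)butyrolactone with a C17 aldehyde that already carries the butenolide.
2. Key disconnection: the ring C5–O1 bond of that lactone leads back to achiral 6-methylhepta-4,6-dienoic acid. An enantioselective Pd–H hydrolactonisation closes the ring and sets the only stereocentre. The acid comes from a Wittig reaction of (3-carboxypropyl)triphenylphosphonium bromide with methacrolein.
3. The C17 aldehyde comes from periodate cleavage of a terminal epoxide. The butenolide–CH2 bond comes from a B-alkyl Suzuki coupling of 4-bromofuran-2(5H)-one with a diene-derived 9-BBN borane.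
4. The epoxy diene comes from (2E,6E)-farnesol, which supplies both E-trisubstituted alkenes, by terminal epoxidation, MnO2 oxidation and methylenation.
5. Ring order: the butenolide ring is bought and attached in step 4, the γ-lactone ring is closed in step 7, and the fragments are joined in step 8.

Assumption: step 7 is written for the ligand enantiomer that gives the (S)-lactone. Both hands of the ligand are equally available, and the first run fixes which is used.

## Route

Step 1
Reactants: 1 (2E,6E)-farnesol
Product: 3 (2E,6E)-9-(3,3-dimethyloxiran-2-yl)-3,7-dimethylnona-2,6-dien-1-ol (10,11-epoxyfarnesol; racemic at the epoxide carbon), via terminal bromohydrin 2 (not isolated)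
Conditions: NBS (1.05 equiv), THF–H2O 2:1, 0 °C, 1.5 h; then K2CO3 (3 equiv), MeOH, rt, 2 h (one pot)
Reagents that add atoms: water, O (its O becomes the epoxide O); N-bromosuccinimide, O=C1CCC(=O)N1Br (its Br sits only in 2)
Why: This is a van Tamelen-type terminal bromohydrin formation: NBS in aqueous THF attacks the most exposed isopropylidene alkene (the 2,3-alkene is deactivated by the allylic OH), water opens the bromonium ion at the tertiary carbon, carbonate closes the epoxide by intramolecular Williamson SN2, and the new centre is racemic but is excised in step 5.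

Step 2
Reactants: 3 10,11-epoxyfarnesol
Product: 4 (2E,6E)-9-(3,3-dimethyloxiran-2-yl)-3,7-dimethylnona-2,6-dienal
Conditions: activated MnO2 (15 equiv), CH2Cl2, rt, 4 h
Reagents that add atoms: none
Why: Selective allylic alcohol oxidation on MnO2 runs under neutral heterogeneous conditions that leave the epoxide, the isolated alkene and the 2E geometry untouched.

Step 3
Reactants: 4 epoxy enal
Product: 5 3-[(3E,7E)-3,7-dimethyldeca-3,7,9-trien-1-yl]-2,2-dimethyloxirane
Conditions: Ph3PCH3Br (1.3 equiv), n-BuLi (1.25 equiv), THF, 0 °C; then 4, −78 °C to rt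
Reagents that add atoms: methyltriphenylphosphonium bromide, C[P+](c1ccccc1)(c1ccccc1)c1ccccc1.[Br-]
Why: Wittig methylenation (1,2-addition of the non-stabilised ylide to the enal) gives the terminal 1,3-diene without touching the epoxide or the E alkenes.

Step 4
Reactants: 5 epoxy triene; 6 4-bromofuran-2(5H)-one
Product: 8 4-[(3E,7E)-10-(3,3-dimethyloxiran-2-yl)-4,8-dimethyldeca-3,7-dien-1-yl]furan-2(5H)-one, via homoallylic B-alkyl-9-BBN 7 (not isolated)
Conditions: 9-BBN (1.05 equiv), THF, 0 °C to rt, 3 h; then 6 (1.1 equiv), PdCl2(dppf)·CH2Cl2 (5 mol %), AsPh3 (5 mol %), 3 M aq K3PO4 (2 equiv), DMF, rt, 12 h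
Reagents that add atoms: 9-borabicyclo[3.3.1]nonane, B1C2CCCC1CCC2 (its boron cage sits only in 7; only its H stays in 8)
Why: Bulky 9-BBN hydroborates only the monosubstituted vinyl terminus of the diene (anti-Markovnikov), and the resulting homoallylic borane undergoes B-alkyl Suzuki–Miyaura coupling with the vinylogous acyl bromide 6 at room temperature under mild phosphate base, so the epoxide and butenolide survive.

Step 5
Reactants: 8 epoxy butenolide
Product: 9 (4E,8E)-4,8-dimethyl-11-(5-oxo-2,5-dihydrofuran-3-yl)undeca-4,8-dienal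
Conditions: H5IO6 (1.3 equiv), THF–H2O 4:1, 0 °C, 1 h
Reagents that add atoms: none
Why: Periodic acid hydrolyses the trisubstituted epoxide (water enters at the tertiary carbon) and cleaves the glycol in the same pot (Malaprade cleavage), which removes the racemic centre as acetone while the alkenes and the electron-poor butenolide stay inert.

Step 6
Reactants: 10 (3-carboxypropyl)triphenylphosphonium bromide; 11 methacrolein
Product: 13 (Z)-6-methylhepta-4,6-dienoic acid, via ylide carboxylate 12 (not isolated)
Conditions: NaHMDS (2.1 equiv), THF, 0 °C; then 11, −78 °C to rt; 1 M HCl work-up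
Reagents that add atoms: sodium hexamethyldisilazide, [Na+].C[Si](C)(C)[N-][Si](C)(C)C (its Na sits only in 12)
Why: Wittig olefination with the non-stabilised ylide-carboxylate adds 1,2 to the enal and gives mainly the Z diene (about 9:1), and this geometry is erased in step 7.

Step 7 (key step)
Reactants: 13 (Z)-6-methylhepta-4,6-dienoic acid
Product: 14 (S)-5-(2-methylprop-1-en-1-yl)dihydrofuran-2(3H)-one
Conditions: Pd2(dba)3·CHCl3 (2.5 mol %), DACH-naphthyl Trost ligand (6 mol %, whichever enantiomer leads to (S)-14), toluene (0.1 M), 25 °C, ca. 16 h, stopped at full conversion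
Reagents that add atoms: none
Why: Proposed new method: enantioselective Pd–H hydrolactonisation (intramolecular 1,4-hydroacyloxylation) of a 1,3-dienoic acid, in which the substrate's own CO2H protonates the L*Pd(0)–diene complex at the unsubstituted C7 terminus to give a 1,1-dimethyl-3-alkyl-π-allylpalladium carboxylate; its two faces and its syn/anti forms interconvert fast by η3–η1–η3 slippage (the faces through the CMe2 terminus, which carries two identical groups), so the Z/E ratio of 13 does not matter; the tethered carboxylate, held by hydrogen bonding to a ligand amide N–H, then attacks the less hindered secondary terminus C4 anti to Pd in a 5-exo closure, so the new C4–O bond forms the ring and sets the (S) centre under Curtin–Hammett control; attack at CMe2 would need a seven-membered ring, there is no uncatalysed background, and the trisubstituted alkene of 14 binds Pd(0) poorly, so re-ionisation should be slow at 25 °C; the closest known reaction types are Pd/Trost-ligand hydroamination of 1,3-dienes, Rh–H addition of carboxylic acids to allenes to give branched allylic esters, and Pd-catalysed asymmetric allylic esterification with carboxylate nucleophiles.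

Step 8
Reactants: 14 (S)-lactone; 9 butenolide aldehyde
Product: 18 (3E,5S)-3-[(4E,8E)-4,8-dimethyl-11-(5-oxo-2,5-dihydrofuran-3-yl)undeca-4,8-dien-1-ylidene]-5-(2-methylprop-1-en-1-yl)dihydrofuran-2(3H)-one (target), via lithium enolate 15 (not isolated), via lithium aldolate 16 (not isolated), via mesylate 17 (not isolated)
Conditions: 14 (1.1 equiv), LDA (1.1 equiv), THF, −78 °C, 30 min; 9 (1.0 equiv), −78 °C, 20 min; MsCl (1.5 equiv), −78 to 0 °C; DBU (3 equiv), 0 °C to rt, 1 h
Reagents that add atoms: lithium diisopropylamide, [Li+].CC(C)[N-]C(C)C (its Li sits only in 15 and 16); methanesulfonyl chloride, CS(=O)(=O)Cl (its CH3SO2 group sits only in 17)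
Why: Aldol addition of the lactone enolate to the aldehyde is much faster at −78 °C than attack on or deprotonation of the hindered butenolide, and O-mesylation followed by DBU-induced E1cB elimination converges both aldol diastereomers on the thermodynamically preferred E alkylidene lactone (chain anti to C=O; expected E:Z at least 10:1, minor isomer removed by chromatography), while C5 is not acidic and stays S.

## Compound list
1 | (2E,6E)-farnesol | CC(C)=CCC/C(C)=C/CC/C(C)=C/CO | starting material
2 | (2E,6E)-10-bromo-3,7,11-trimethyldodeca-2,6-diene-1,11-diol (racemic) | CC(C)(O)C(Br)CC/C(C)=C/CC/C(C)=C/CO | intermediate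
3 | (2E,6E)-9-(3,3-dimethyloxiran-2-yl)-3,7-dimethylnona-2,6-dien-1-ol (racemic) | CC1(C)OC1CC/C(C)=C/CC/C(C)=C/CO | intermediate
4 | (2E,6E)-9-(3,3-dimethyloxiran-2-yl)-3,7-dimethylnona-2,6-dienal (racemic) | CC1(C)OC1CC/C(C)=C/CC/C(C)=C/C=O | intermediate
5 | 3-[(3E,7E)-3,7-dimethyldeca-3,7,9-trien-1-yl]-2,2-dimethyloxirane (racemic) | CC1(C)OC1CC/C(C)=C/CC/C(C)=C/C=C | intermediate
6 | 4-bromofuran-2(5H)-one | O=C1C=C(Br)CO1 | starting material
7 | 9-[(3E,7E)-10-(3,3-dimethyloxiran-2-yl)-4,8-dimethyldeca-3,7-dien-1-yl]-9-borabicyclo[3.3.1]nonane | CC1(C)OC1CC/C(C)=C/CC/C(C)=C/CCB1C2CCCC1CCC2 | intermediate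
8 | 4-[(3E,7E)-10-(3,3-dimethyloxiran-2-yl)-4,8-dimethyldeca-3,7-dien-1-yl]furan-2(5H)-one (racemic) | CC1(C)OC1CC/C(C)=C/CC/C(C)=C/CCC2=CC(=O)OC2 | intermediate
9 | (4E,8E)-4,8-dimethyl-11-(5-oxo-2,5-dihydrofuran-3-yl)undeca-4,8-dienal | O=CCC/C(C)=C/CC/C(C)=C/CCC1=CC(=O)OC1 | intermediate
10 | (3-carboxypropyl)triphenylphosphonium bromide | OC(=O)CCC[P+](c1ccccc1)(c1ccccc1)c1ccccc1.[Br-] | starting material
11 | methacrolein | CC(=C)C=O | starting material
12 | sodium 4-(triphenyl-λ5-phosphanylidene)butanoate | [Na+].[O-]C(=O)CCC=P(c1ccccc1)(c1ccccc1)c1ccccc1 | intermediate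
13 | (Z)-6-methylhepta-4,6-dienoic acid | CC(=C)/C=C\CCC(=O)O | intermediate
14 | (S)-5-(2-methylprop-1-en-1-yl)dihydrofuran-2(3H)-one | CC(C)=C[C@@H]1CCC(=O)O1 | intermediate
15 | lithium enolate of 14 | CC(C)=C[C@@H]1CC=C([O-])O1.[Li+] | intermediate
16 | lithium aldolate of 14 and 9 (mixture at the two new centres) | CC(C)=C[C@@H]1CC(C([O-])CC/C(C)=C/CC/C(C)=C/CCC2=CC(=O)OC2)C(=O)O1.[Li+] | intermediate
17 | mesylate of the aldol adduct (mixture at the two new centres) | CC(C)=C[C@@H]1CC(C(OS(C)(=O)=O)CC/C(C)=C/CC/C(C)=C/CCC2=CC(=O)OC2)C(=O)O1 | intermediate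
18 | CNP0237694.1 | CC(C)=C[C@@H]1C/C(=C\CC/C(C)=C/CC/C(C)=C/CCC2=CC(=O)OC2)C(=O)O1 | target

## Summary
Total step count: 8.
Longest linear sequence: 6 (steps 1–5, then step 8). Steps 6 and 7 form the short branch.

### The three steps most likely to fail

**Step 7 (proposed new step).**
- Risks:
  - An aliphatic acid may generate Pd–H only slowly.
  - Pd(0) may re-ionise the allylic lactone and erode the ee.
  - The level and sense of induction are untested.
- Fallback (known chemistry only): it sets out from 13 and comes back at 14.
  - Catalytic TfOH (5 mol %, CH2Cl2, 0 °C) closes the ring by ordinary Brønsted-acid hydrolactonisation, giving racemic 5-(2-methylprop-1-en-1-yl)dihydrofuran-2(3H)-one F1.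
  - MeNH(OMe)·HCl with i-PrMgCl opens it to racemic 4-hydroxy-N-methoxy-N,6-dimethylhept-5-enamide F2.
  - MnO2 oxidises the allylic alcohol to the enone N-methoxy-N,6-dimethyl-4-oxohept-5-enamide F3.
  - Corey–Bakshi–Shibata reduction with (R)-Me-CBS and catecholborane (toluene, −78 °C; the alkenyl group acts as the large substituent) gives (S)-4-hydroxy-N-methoxy-N,6-dimethylhept-5-enamide F4.
  - F4 lactonises with catalytic PPTS to 14. All of the racemate is funnelled into one enantiomer, and the centre is set by hydride delivery.

**Step 8.**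
- Risks:
  - The C5–H of the butenolide in 9 is acidic towards the enolate and DBU.
  - The exocyclic alkene may drift under DBU.
  - The E:Z ratio may be incomplete in a one-pot sequence.
- Fallback: it sets out from 14 and comes back at 18.
  - LDA, then ClP(O)(OEt)2, then more LDA (enol phosphate to phosphonate 1,3-shift) converts 14 into diethyl [(5S)-5-(2-methylprop-1-en-1-yl)-2-oxotetrahydrofuran-3-yl]phosphonate F5.
  - A Horner–Wadsworth–Emmons reaction of F5 with 9 under Masamune–Roush conditions (LiCl, i-Pr2NEt, MeCN, 0 °C to rt) gives 18 with a weakly basic nucleophile.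
  - The E isomer is separated from any Z isomer by chromatography.

**Step 4.**
- Risks:
  - Bromide 6 is hydrolysed to tetronic acid by aqueous base.
  - Some allylborane may form from the diene.
  - Protodeboronation may occur.
- Fallback: it sets out from 5 (through the same borane 7) and comes back at 8.
  - Instead of cross-coupling a preformed ring, the ring is built on the chain. Copper-catalysed conjugate addition of 7 to ethyl 4-hydroxybut-2-ynoate (CuOAc, P(OPh)3, catalytic KOt-Bu, t-BuOH, dioxane, 40 °C) is a formal syn-hydroalkylation.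
  - It gives ethyl (2Z,6E,10E)-13-(3,3-dimethyloxiran-2-yl)-3-(hydroxymethyl)-7,11-dimethyltrideca-2,6,10-trienoate F6.
  - In F6 the CH2OH and CO2Et groups are cis and lactonise (catalytic PPTS, rt) to 8.

## Further compounds
F1 | step 7 | racemic 5-(2-methylprop-1-en-1-yl)dihydrofuran-2(3H)-one | CC(C)=CC1CCC(=O)O1
F2 | step 7 | racemic 4-hydroxy-N-methoxy-N,6-dimethylhept-5-enamide | CC(C)=CC(O)CCC(=O)N(C)OC
F3 | step 7 | N-methoxy-N,6-dimethyl-4-oxohept-5-enamide | CC(C)=CC(=O)CCC(=O)N(C)OC
F4 | step 7 | (S)-4-hydroxy-N-methoxy-N,6-dimethylhept-5-enamide | CC(C)=C[C@@H](O)CCC(=O)N(C)OC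
F5 | step 8 | diethyl [(5S)-5-(2-methylprop-1-en-1-yl)-2-oxotetrahydrofuran-3-yl]phosphonate | CC(C)=C[C@@H]1CC(P(=O)(OCC)OCC)C(=O)O1
F6 | step 4 | ethyl (2Z,6E,10E)-13-(3,3-dimethyloxiran-2-yl)-3-(hydroxymethyl)-7,11-dimethyltrideca-2,6,10-trienoate | CC1(C)OC1CC/C(C)=C/CC/C(C)=C/CC/C(CO)=C/C(=O)OCC
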